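The spermidine chain is disconnected at N4–C3, the bond between the central nitrogen and the three-carbon arm. That arm, C(=O)–N1H–CH2–CH2–C3H2, is the opened form of a 2-styryl-5,6-dihydro-4H-1,3-oxazine: ring atoms O1 and C2 become the amide carbonyl, N3 becomes N1, and C4–C6 become the propyl carbons, with the O–CH2 carbon C6 as the electrophile once N3 is protonated. Attack by the free primary amine of an N8-acylated putrescine forges N4–C3 and unveils the N1 amide in one operation, so no nitrogen needs protection. Both partners derive from 3,4-dimethoxycinnamic acid; the four methyl ethers are removed at the end with BBr3.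

Key step: step 5

Remark on numbering: spermidine is taken as 4-azaoctane-1,8-diamine, so the three-carbon arm links N1 to N4 and the four-carbon arm links N4 to N8. The oxazine therefore delivers the N1-acylaminopropyl unit, and the amide nitrogen already present in the nucleophile is N8.

Assumption: the target is wanted as the free base as drawn. The demethylation first gives its hydrobromide, which is neutralised under argon; the salt remains the better storage form.

Step 1
Reactants: 1 (E)-3,4-dimethoxycinnamic acid
Product: 2 (E)-3,4-dimethoxycinnamoyl chloride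
Conditions: (COCl)2 (1.3 equiv), DMF (cat.), CH2Cl2, 0 °C to rt; evaporated and used crude in steps 2 and 4
Reagents that add atoms: oxalyl chloride, O=C(Cl)C(=O)Cl
Why: Acyl chloride formation by the DMF-catalysed oxalyl chloride method (Vilsmeier-type activation) is routine for cinnamic acids and should leave the (E)-alkene and the aryl methyl ethers untouched.

Step 2
Reactants: 2 (E)-3,4-dimethoxycinnamoyl chloride; 3 3-aminopropan-1-ol
Product: 4 (E)-3-(3,4-dimethoxyphenyl)-N-(3-hydroxypropyl)prop-2-enamide
Conditions: 3 (1.2 equiv), Et3N (1.5 equiv), CH2Cl2, −10 °C to rt, 2 added dropwise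
Reagents that add atoms: none
Why: Schotten–Baumann-type N-acylation, in which the primary amine of 3 is far more nucleophilic than its hydroxyl group, so that adding 2 to the cold amino alcohol should give the hydroxy amide chemoselectively with the (E)-geometry retained.

Step 3
Reactants: 4 (E)-3-(3,4-dimethoxyphenyl)-N-(3-hydroxypropyl)prop-2-enamide
Product: 6 2-[(E)-2-(3,4-dimethoxyphenyl)ethenyl]-5,6-dihydro-4H-1,3-oxazine, via primary tosylate 5 (not isolated)
Conditions: TsCl (1.2 equiv), Et3N (3 equiv), DMAP (0.1 equiv), ClCH2CH2Cl, 0 °C then 70 °C; aq. NaHCO3 work-up, Et3N-deactivated silica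
Reagents that add atoms: none
Why: Cyclodehydration of an N-(3-hydroxypropyl)amide, in which tosylation of the primary alcohol is followed by 6-exo-tet displacement of tosylate by the amide oxygen and deprotonation by Et3N, the standard sulfonate route to 2-oxazolines and 5,6-dihydro-4H-1,3-oxazines.

Step 4
Reactants: 2 (E)-3,4-dimethoxycinnamoyl chloride; 7 putrescine (butane-1,4-diamine)
Product: 8 (E)-N-(4-aminobutyl)-3-(3,4-dimethoxyphenyl)prop-2-enamide
Conditions: 7 (8 equiv), CH2Cl2, −10 °C, 2 in CH2Cl2 added dropwise over 2 h; water wash, then acid–base extraction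
Reagents that add atoms: none
Why: Statistical monoacylation of a symmetrical diamine, in which slow addition of 2 to a large excess of cold putrescine keeps free diamine far above the concentration of 8; the surplus diamine serves as HCl acceptor and washes out with water, and any neutral bis-amide is left behind on acid–base extraction.

Step 5
Reactants: 6 2-[(E)-2-(3,4-dimethoxyphenyl)ethenyl]-5,6-dihydro-4H-1,3-oxazine; 8 (E)-N-(4-aminobutyl)-3-(3,4-dimethoxyphenyl)prop-2-enamide
Product: 9 N1,N8-bis[(E)-3,4-dimethoxycinnamoyl]spermidine, (2E)-3-(3,4-dimethoxyphenyl)-N-{4-[(3-{[(2E)-3-(3,4-dimethoxyphenyl)prop-2-enoyl]amino}propyl)amino]butyl}prop-2-enamide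
Conditions: 8 (3 equiv), TsOH (0.3 equiv, dried azeotropically), PhCl–NMP 4:1, 125 °C, Ar, 6 added slowly by syringe pump; aq. NaOH work-up, excess 8 recovered on silica (CH2Cl2/MeOH/NH3)
Reagents that add atoms: none
Why: Proton transfer from the ammonium tosylate of 8 to N3 of 6 gives a small stationary amount of the 2-styryl-oxazinium ion, whose O–CH2 carbon C6 is attacked by the free primary amine in an SN2 displacement; the O1–C6 bond breaks, the oxygen leaves as the carbonyl of a neutral secondary amide, and the N4–C3 bond of the spermidine chain is formed. The closest known reactions are the acid- or Zn(OAc)2-catalysed aminolysis of 2-oxazolines to N-(2-aminoethyl)amides and the amine end-capping of oxazolinium and oxazinium chain ends in cationic ring-opening polymerisation. No ring is closed and no stereocentre is created, and both (E)-alkenes are spectators. The step needs attack at C6 instead of C2 or the styryl β-carbon: adducts at C2 and aza-Michael adducts should revert on heating, and the β-carbon is deactivated by the electron-rich 3,4-dimethoxyphenyl group, whereas opening at C6 gives the amide irreversibly. It also needs a single alkylation of the amine and no chain growth of 6 on itself, which the threefold excess of 8, the slow addition of 6 and the preferential protonation of the more basic, more hindered secondary amine 9 should secure. N1 appears as an amide only in the bond-forming event and N8 is already an amide, so neither can compete as a nucleophile.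

Step 6
Reactants: 9 N1,N8-bis[(E)-3,4-dimethoxycinnamoyl]spermidine
Product: 10 N1,N8-bis[(E)-caffeoyl]spermidine, (2E)-3-(3,4-dihydroxyphenyl)-N-{4-[(3-{[(2E)-3-(3,4-dihydroxyphenyl)prop-2-enoyl]amino}propyl)amino]butyl}prop-2-enamide
Conditions: BBr3 (1 M in CH2Cl2, 12 equiv), CH2Cl2, −78 °C to rt; MeOH, 0 °C, evaporation; degassed aq. NaHCO3 to pH 7–8 under Ar, reversed-phase chromatography
Reagents that add atoms: none
Why: Lewis-acid ether cleavage, in which BBr3 coordinates each aryl methyl ether oxygen and bromide removes the methyl group by SN2 as MeBr; the excess covers the reagent bound by the two amides and the amine, and methanolysis then frees the catechols from boron while the (E)-cinnamoyl amides should be unaffected, as in established demethylations of 3,4-dimethoxycinnamamides to caffeoyl amides.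

Compound list
1 | (E)-3,4-dimethoxycinnamic acid, (2E)-3-(3,4-dimethoxyphenyl)prop-2-enoic acid | COc1ccc(/C=C/C(=O)O)cc1OC | starting material
2 | (E)-3,4-dimethoxycinnamoyl chloride | COc1ccc(/C=C/C(=O)Cl)cc1OC | intermediate
3 | 3-aminopropan-1-ol | NCCCO | starting material
4 | (E)-3-(3,4-dimethoxyphenyl)-N-(3-hydroxypropyl)prop-2-enamide | COc1ccc(/C=C/C(=O)NCCCO)cc1OC | intermediate
5 | 3-{[(2E)-3-(3,4-dimethoxyphenyl)prop-2-enoyl]amino}propyl 4-methylbenzenesulfonate (primary tosylate, not isolated) | COc1ccc(/C=C/C(=O)NCCCOS(=O)(=O)c2ccc(C)cc2)cc1OC | intermediate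
6 | 2-[(E)-2-(3,4-dimethoxyphenyl)ethenyl]-5,6-dihydro-4H-1,3-oxazine | COc1ccc(/C=C/C2=NCCCO2)cc1OC | intermediate
7 | putrescine (butane-1,4-diamine) | NCCCCN | starting material
8 | (E)-N-(4-aminobutyl)-3-(3,4-dimethoxyphenyl)prop-2-enamide | COc1ccc(/C=C/C(=O)NCCCCN)cc1OC | intermediate
9 | N1,N8-bis[(E)-3,4-dimethoxycinnamoyl]spermidine | COc1ccc(/C=C/C(=O)NCCCCNCCCNC(=O)/C=C/c2ccc(OC)c(OC)c2)cc1OC | intermediate
10 | N1,N8-bis[(E)-caffeoyl]spermidine | O=C(/C=C/c1ccc(O)c(O)c1)NCCCCNCCCNC(=O)/C=C/c1ccc(O)c(O)c1 | target

Total step count: 6
Longest linear sequence: 5 steps (steps 1, 2, 3, 5, 6); step 4 is the side branch from 2.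

Steps most likely to fail

Step 5. The amine may add at C2 and drain material into amidine-type adducts, the oxazinium ion may be captured by N3 of a second oxazine so that 6 oligomerises, or N4 may be alkylated a second time. The fallback forms the same N4–C3 bond by reductive amination. It sets out from 4, which would be oxidised with Dess–Martin periodinane (CH2Cl2, NaHCO3) to the aldehyde (E)-3-(3,4-dimethoxyphenyl)-N-(3-oxopropyl)prop-2-enamide F1. This would be used at once, condensed with an excess of 8 and reduced with NaBH(OAc)3 (ClCH2CH2Cl, AcOH), returning to the route at 9.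

Step 6. Boron complexes of the amine and amides may precipitate and stall the cleavage before all four ethers are gone, and the basic catechol product may oxidise during isolation. The fallback masks N4 through the deprotection. It sets out from 9, which would be acylated with (CF3CO)2O and Et3N (CH2Cl2, −20 °C) to N4-trifluoroacetyl-N1,N8-bis[(E)-3,4-dimethoxycinnamoyl]spermidine F2, a neutral and soluble substrate. BBr3 in CH2Cl2 followed by MeOH would then give N4-trifluoroacetyl-N1,N8-bis[(E)-caffeoyl]spermidine F3, which can be purified on silica as a neutral tetraphenol. Cleavage of the trifluoroacetamide with K2CO3 in degassed MeOH–H2O under argon, followed by neutralisation with AcOH, returns to the route at 10.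

Step 3. Closure of the six-membered ring by the neutral amide oxygen may be slow, so that chloride from the amine hydrochloride displaces the tosylate and the open-chain material accumulates. The fallback closes the ring from an amidate anion onto a halide instead. It sets out from 2, which would be combined with commercial 3-chloropropylamine hydrochloride (Et3N, CH2Cl2, 0 °C) to give (E)-N-(3-chloropropyl)-3-(3,4-dimethoxyphenyl)prop-2-enamide F4. Deprotonation with NaH in THF (NaI cat., 0 °C to reflux) should cause O-alkylative 6-exo-tet ring closure, returning to the route at 6.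

Further compounds
F1 | step 5 | (E)-3-(3,4-dimethoxyphenyl)-N-(3-oxopropyl)prop-2-enamide | COc1ccc(/C=C/C(=O)NCCC=O)cc1OC
F2 | step 6 | N4-trifluoroacetyl-N1,N8-bis[(E)-3,4-dimethoxycinnamoyl]spermidine | COc1ccc(/C=C/C(=O)NCCCCN(CCCNC(=O)/C=C/c2ccc(OC)c(OC)c2)C(=O)C(F)(F)F)cc1OC
F3 | step 6 | N4-trifluoroacetyl-N1,N8-bis[(E)-caffeoyl]spermidine | O=C(/C=C/c1ccc(O)c(O)c1)NCCCCN(CCCNC(=O)/C=C/c1ccc(O)c(O)c1)C(=O)C(F)(F)F
F4 | step 3 | (E)-N-(3-chloropropyl)-3-(3,4-dimethoxyphenyl)prop-2-enamide | COc1ccc(/C=C/C(=O)NCCCCl)cc1OC
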